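**Retrosynthetic overview**

The target is read as 3β-acetoxylabda-7,13E-dien-15-oic acid (trans-decalin, 5α-H, 9α-H, 10β-CH3); labdane numbering is used for every intermediate, with β meaning the face of the C10 methyl.
Enabling feature: in ring A the quaternary C4 with its two methyls (C18, C19) lies between the oxygenated C3 and C5. C4 + C18 + C19 is therefore a 2-propenyl group on C5 in disguise, and ring B (C5–C10 with the C8 methyl) is the ring of (R)-carvone. A hydrogen atom added to the propenyl CH2 gives a tertiary C4 radical that sits 1,6 to a C3 aldehyde.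
Disconnections (retro): OAc and CO2H (acetylation, saponification); C3–C4 (reductive olefin–aldehyde cyclization, closes ring A); C3 aldehyde from a C10 allyl group; C13=C14 enoate from a terminal alkyne; C9–H and the C7=C8 alkene from a 7-ol by allylic-diazene transposition; C9–C11 by 1,2-addition to the carvone carbonyl and oxidative 1,3-transposition; C10 quaternary centre by double α′-alkylation of carvone.
Ring order: ring B is bought with carvone and receives C10, C9 and the whole side chain first; ring A is closed last, in step 10.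

Key step: step 10

Remark: 3 is used as its C10 epimer mixture and 8 as its C9 epimer mixture, because both centres are erased in the following step; the SMILES show the expected major epimer.

**Route**

Step 1
Reactants: 1 (R)-(−)-carvone
Product: 3 (5R,6S)-2,6-dimethyl-5-(prop-1-en-2-yl)cyclohex-2-en-1-one (6-methylcarvone; C10 epimers), via kinetic lithium dienolate of carvone 2 (not isolated)
Conditions: LiN(i-Pr)2 (LDA), THF, −78 °C; MeI, −78 to 0 °C
Reagents that add atoms: iodomethane, CI
Why: Kinetic α′-deprotonation at C10 gives the cross-conjugated lithium enolate, which is C-methylated (enolate alkylation); the new C10 centre is planarised again in step 2, so its configuration does not matter.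

Step 2
Reactants: 3 (5R,6S)-2,6-dimethyl-5-(prop-1-en-2-yl)cyclohex-2-en-1-one
Product: 5 (5S,6S)-2,6-dimethyl-6-(prop-2-en-1-yl)-5-(prop-1-en-2-yl)cyclohex-2-en-1-one (allyl trans and methyl cis to the isopropenyl group), via lithium enolate (C9=C10) 4 (not isolated)
Conditions: LiN(i-Pr)2, THF, −78 to 0 °C; allyl bromide, DMPU, −78 °C to rt
Reagents that add atoms: allyl bromide, C=CCBr
Why: In this second enolate alkylation allyl bromide should approach the tetrasubstituted enolate anti to the neighbouring C5 isopropenyl group, which sets the quaternary C10 with the allyl group (future C1–C3) trans and the methyl (C20) cis to the isopropenyl group, the relation a trans-decalin needs.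

Step 3
Reactants: 5 (5S,6S)-2,6-dimethyl-6-(prop-2-en-1-yl)-5-(prop-1-en-2-yl)cyclohex-2-en-1-one; 6 4-bromo-1-(trimethylsilyl)but-1-yne
Product: 8 6-allyl-2,6-dimethyl-5-(prop-1-en-2-yl)-1-[4-(trimethylsilyl)but-3-yn-1-yl]cyclohex-2-en-1-ol (tertiary 9-ol), via [4-(trimethylsilyl)but-3-yn-1-yl]magnesium bromide 7 (not isolated)
Conditions: 6, Mg, THF, rt to 40 °C; anhydrous CeCl3, THF, −78 °C; then 5, −78 to 0 °C; aq. NH4Cl
Reagents that add atoms: none
Why: Organocerium-type (Grignard/CeCl3) 1,2-addition to the hindered enone carbonyl brings in C11–C14, CeCl3 suppressing enolisation and reduction; the C9 carbinol centre (attack expected anti to the axial C10 methyl) is erased in step 4.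

Step 4
Reactants: 8 6-allyl-2,6-dimethyl-5-(prop-1-en-2-yl)-1-[4-(trimethylsilyl)but-3-yn-1-yl]cyclohex-2-en-1-ol
Product: 9 4-allyl-2,4-dimethyl-5-(prop-1-en-2-yl)-3-[4-(trimethylsilyl)but-3-yn-1-yl]cyclohex-2-en-1-one (7-oxo, C8=C9)
Conditions: C5H5NH[CrO3Cl] (pyridinium chlorochromate), NaOAc, 4 Å MS, CH2Cl2, rt
Reagents that add atoms: pyridinium chlorochromate, [O-][Cr](=O)(=O)Cl.c1cc[nH+]cc1
Why: Babler–Dauben oxidative 1,3-transposition: the tertiary allylic chromate ester undergoes a [3,3] shift to the secondary C7 chromate, which is oxidised to the enone, so oxygen moves from C9 to C7 and the alkene to C8=C9.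

Step 5
Reactants: 9 4-allyl-2,4-dimethyl-5-(prop-1-en-2-yl)-3-[4-(trimethylsilyl)but-3-yn-1-yl]cyclohex-2-en-1-one
Product: 10 4-allyl-2,4-dimethyl-5-(prop-1-en-2-yl)-3-[4-(trimethylsilyl)but-3-yn-1-yl]cyclohex-2-en-1-ol (7β-OH, cis to the isopropenyl group)
Conditions: NaBH4, CeCl3·7H2O, MeOH, −20 to 0 °C
Reagents that add atoms: none
Why: Luche 1,2-reduction; hydride should attack C7 from the α face, away from the isopropenyl-bearing face, to give the 7β-alcohol cis to the isopropenyl group, as in the reduction of carvone to cis-carveol.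

Step 6
Reactants: 10 4-allyl-2,4-dimethyl-5-(prop-1-en-2-yl)-3-[4-(trimethylsilyl)but-3-yn-1-yl]cyclohex-2-en-1-ol
Product: 13 {4-[6-allyl-2,6-dimethyl-5-(prop-1-en-2-yl)cyclohex-2-en-1-yl]but-1-yn-1-yl}trimethylsilane (side chain on C9 β; 9α-H; C7=C8), via 7α-sulfonylhydrazine Mitsunobu adduct 11 (not isolated), via 7α-allylic diazene 12 (not isolated)
Conditions: 2-nitrobenzenesulfonylhydrazide (NBSH), PPh3, DEAD, N-methylmorpholine, −30 °C; then 23 °C
Reagents that add atoms: none
Why: Mitsunobu displacement by NBSH inverts C7, loss of the sulfinic acid gives the 7α-allylic diazene, and its retro-ene (sigmatropic) loss of N2 delivers hydrogen suprafacially to the α face of C9 while the alkene moves to C7=C8, which sets C9 (9α-H, side chain β) from the C7 carbinol.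

Step 7
Reactants: 13 {4-[6-allyl-2,6-dimethyl-5-(prop-1-en-2-yl)cyclohex-2-en-1-yl]but-1-yn-1-yl}trimethylsilane
Product: 14 4-[6-allyl-2,6-dimethyl-5-(prop-1-en-2-yl)cyclohex-2-en-1-yl]but-1-yne
Conditions: K2CO3, MeOH, rt
Reagents that add atoms: none
Why: Base-catalysed methanolysis of the alkynyl C–Si bond (protodesilylation) frees the terminal alkyne, and nothing else in the molecule is base-labile.

Step 8
Reactants: 14 4-[6-allyl-2,6-dimethyl-5-(prop-1-en-2-yl)cyclohex-2-en-1-yl]but-1-yne
Product: 16 methyl (2E)-5-[6-allyl-2,6-dimethyl-5-(prop-1-en-2-yl)cyclohex-2-en-1-yl]-3-methylpent-2-enoate, via (E)-alkenyldimethylalane 15 (not isolated)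
Conditions: Me3Al, Cp2ZrCl2 (cat.), H2O (1 equiv), CH2Cl2, −20 °C; then ClCO2Me, −20 °C to rt; aq. HCl
Reagents that add atoms: trimethylaluminium, C[Al](C)C; methyl chloroformate, COC(=O)Cl
Why: Zirconium-catalysed Negishi methylalumination adds CH3 and Al syn across the terminal alkyne with Al on the terminal carbon, and acylation of the alkenylalane with retention should give only the (E)-3-methyl-2-enoate, the alkenes being carbometalated far more slowly than the alkyne at −20 °C.

Step 9
Reactants: 16 methyl (2E)-5-[6-allyl-2,6-dimethyl-5-(prop-1-en-2-yl)cyclohex-2-en-1-yl]-3-methylpent-2-enoate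
Product: 17 methyl (2E)-5-[2,6-dimethyl-6-(3-oxopropyl)-5-(prop-1-en-2-yl)cyclohex-2-en-1-yl]-3-methylpent-2-enoate
Conditions: PdCl2(PhCN)2 (cat.), CuCl2·2H2O (cat.), AgNO2 (cat.), O2 (1 atm), t-BuOH/MeNO2, rt
Reagents that add atoms: dioxygen, O=O
Why: Aldehyde-selective (anti-Markovnikov) nitrite-modified Wacker oxidation, a known reaction of terminal alkenes that carry a quaternary homoallylic carbon; the 1,1-disubstituted and trisubstituted alkenes and the enoate should not react under Wacker conditions.

Step 10
Reactants: 17 methyl (2E)-5-[2,6-dimethyl-6-(3-oxopropyl)-5-(prop-1-en-2-yl)cyclohex-2-en-1-yl]-3-methylpent-2-enoate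
Product: 18 methyl 3β-hydroxylabda-7,13E-dien-15-oate
Conditions: Fe(acac)3 (30 mol %), PhSiH3, EtOH/THF, 0.02 M, 60 °C
Reagents that add atoms: none
Why: Proposed new method: Fe(acac)3 and PhSiH3 in ethanol form an iron hydride that transfers a hydrogen atom to the CH2 terminus of the C5 isopropenyl group (Markovnikov MHAT), which makes the second C4 methyl and a tertiary C4 radical; this radical adds to the C3 aldehyde carbon, and the C3 alkoxy radical is reduced by divalent iron and protonated by ethanol, which drives the reversible addition forward and returns trivalent iron. The closest known reaction types are the Fe(acac)3/PhSiH3 HAT-initiated radical cyclization of alkene-tethered ketones (5-exo and 6-exo attack on C=O) and the intermolecular MHAT-initiated reductive coupling of unactivated olefins with aldehydes; new here is the ring closure onto an aldehyde, which makes the method create a secondary carbinol stereocentre. Ring A closes by 6-exo-trig attack of C4 on C3 along the chain C4–C5–C10–C1–C2–C3, and because the C4 group on C5 (β) and the C1 chain on C10 (α) are trans-diequatorial on ring B, the new ring can only be trans-fused. The new stereocentre C3 is controlled by the chair-like transition state on this template, in which the carbonyl oxygen takes the equatorial position (no 1,3-diaxial contact with the axial hydrogens on C1 and C5) and becomes the 3β-hydroxyl, while C4 is not stereogenic. The step needs three selectivities: HAT at the 1,1-disubstituted alkene rather than at the hindered trisubstituted C7=C8 alkene or the electron-poor enoate (secured by the much higher HAT rate of the unhindered 1,1-disubstituted alkene), bond formation at C4 rather than at the terminal carbon as in a cationic ene or Prins closure (secured by the Markovnikov sense of HAT), and attack on the aldehyde only (the ester carbonyl is out of reach and far less radicophilic).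

Step 11
Reactants: 18 methyl 3β-hydroxylabda-7,13E-dien-15-oate
Product: 19 3β-hydroxylabda-7,13E-dien-15-oic acid
Conditions: LiOH, THF/MeOH/H2O, 40 °C; then aq. HCl to pH 3
Reagents that add atoms: lithium hydroxide, [Li+].[OH-]
Why: Saponification of the methyl ester; the β,β-disubstituted enoate should keep its E geometry under these mild conditions and the hindered secondary alcohol is not affected.

Step 12
Reactants: 19 3β-hydroxylabda-7,13E-dien-15-oic acid
Product: 21 3β-acetoxylabda-7,13E-dien-15-oic acid (target), via mixed acetic carboxylic anhydride 20 (not isolated)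
Conditions: Ac2O, pyridine, DMAP (cat.), rt; then H2O/THF, rt
Reagents that add atoms: acetic anhydride, CC(=O)OC(C)=O
Why: DMAP-catalysed O-acetylation of the equatorial 3β-hydroxyl with retention at C3; the carboxylic acid is acylated in the flask to the mixed anhydride, which is hydrolysed back to the acid in the aqueous stage.

**Compound list**

1 | (R)-(−)-carvone, (5R)-2-methyl-5-(prop-1-en-2-yl)cyclohex-2-en-1-one | CC1=CC[C@H](CC1=O)C(C)=C | starting material
2 | kinetic lithium dienolate of carvone (O–Li on C9, C9=C10) | CC1=CC[C@H](C=C1O[Li])C(C)=C | intermediate (not isolated)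
3 | (5R,6S)-2,6-dimethyl-5-(prop-1-en-2-yl)cyclohex-2-en-1-one (6-methylcarvone, trans epimer shown) | C[C@@H]1C(=O)C(C)=CC[C@H]1C(C)=C | intermediate
4 | lithium enolate of 3 (C9=C10) | CC1=C(O[Li])C(C)=CC[C@H]1C(C)=C | intermediate (not isolated)
5 | (5S,6S)-2,6-dimethyl-6-(prop-2-en-1-yl)-5-(prop-1-en-2-yl)cyclohex-2-en-1-one | C=CC[C@]1(C)C(=O)C(C)=CC[C@H]1C(C)=C | intermediate
6 | 4-bromo-1-(trimethylsilyl)but-1-yne | C[Si](C)(C)C#CCCBr | starting material
7 | [4-(trimethylsilyl)but-3-yn-1-yl]magnesium bromide | C[Si](C)(C)C#CCC[Mg]Br | intermediate (not isolated)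
8 | 6-allyl-2,6-dimethyl-5-(prop-1-en-2-yl)-1-[4-(trimethylsilyl)but-3-yn-1-yl]cyclohex-2-en-1-ol (9β-OH epimer shown) | C=CC[C@]1(C)[C@](O)(CCC#C[Si](C)(C)C)C(C)=CC[C@H]1C(C)=C | intermediate
9 | 4-allyl-2,4-dimethyl-5-(prop-1-en-2-yl)-3-[4-(trimethylsilyl)but-3-yn-1-yl]cyclohex-2-en-1-one (allyl trans to isopropenyl) | C=CC[C@]1(C)C(CCC#C[Si](C)(C)C)=C(C)C(=O)C[C@H]1C(C)=C | intermediate
10 | 4-allyl-2,4-dimethyl-5-(prop-1-en-2-yl)-3-[4-(trimethylsilyl)but-3-yn-1-yl]cyclohex-2-en-1-ol (7β-OH, cis to isopropenyl) | C=CC[C@]1(C)C(CCC#C[Si](C)(C)C)=C(C)[C@@H](O)C[C@H]1C(C)=C | intermediate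
11 | 7α-[N-amino-N-(2-nitrobenzenesulfonyl)amino] Mitsunobu adduct of 10 (C7 inverted) | C=CC[C@]1(C)C(CCC#C[Si](C)(C)C)=C(C)[C@H](N(N)S(=O)(=O)c2ccccc2[N+](=O)[O-])C[C@H]1C(C)=C | intermediate (not isolated)
12 | 7α-allylic diazene (C7–N=NH) | C=CC[C@]1(C)C(CCC#C[Si](C)(C)C)=C(C)[C@H](N=N)C[C@H]1C(C)=C | intermediate (not isolated)
13 | {4-[6-allyl-2,6-dimethyl-5-(prop-1-en-2-yl)cyclohex-2-en-1-yl]but-1-yn-1-yl}trimethylsilane (side chain, C10 methyl and isopropenyl all β; allyl and H9 α) | C=CC[C@]1(C)[C@@H](CCC#C[Si](C)(C)C)C(C)=CC[C@H]1C(C)=C | intermediate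
14 | 4-[6-allyl-2,6-dimethyl-5-(prop-1-en-2-yl)cyclohex-2-en-1-yl]but-1-yne (ring stereochemistry as 13) | C=CC[C@]1(C)[C@@H](CCC#C)C(C)=CC[C@H]1C(C)=C | intermediate
15 | (E)-alkenyldimethylalane from 14 (CH3 on C13, AlMe2 on C14) | C=CC[C@]1(C)[C@@H](CC/C(C)=C/[Al](C)C)C(C)=CC[C@H]1C(C)=C | intermediate (not isolated)
16 | methyl (2E)-5-[6-allyl-2,6-dimethyl-5-(prop-1-en-2-yl)cyclohex-2-en-1-yl]-3-methylpent-2-enoate | C=CC[C@]1(C)[C@@H](CC/C(C)=C/C(=O)OC)C(C)=CC[C@H]1C(C)=C | intermediate
17 | methyl (2E)-5-[2,6-dimethyl-6-(3-oxopropyl)-5-(prop-1-en-2-yl)cyclohex-2-en-1-yl]-3-methylpent-2-enoate | O=CCC[C@]1(C)[C@@H](CC/C(C)=C/C(=O)OC)C(C)=CC[C@H]1C(C)=C | intermediate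
18 | methyl 3β-hydroxylabda-7,13E-dien-15-oate | O[C@H]1CC[C@]2(C)[C@@H](CC/C(C)=C/C(=O)OC)C(C)=CC[C@H]2C1(C)C | intermediate
19 | 3β-hydroxylabda-7,13E-dien-15-oic acid | O[C@H]1CC[C@]2(C)[C@@H](CC/C(C)=C/C(=O)O)C(C)=CC[C@H]2C1(C)C | intermediate
20 | acetic 3β-acetoxylabda-7,13E-dien-15-oic anhydride | CC(=O)O[C@H]1CC[C@]2(C)[C@@H](CC/C(C)=C/C(=O)OC(C)=O)C(C)=CC[C@H]2C1(C)C | intermediate (not isolated)
21 | 3β-acetoxylabda-7,13E-dien-15-oic acid (CNP0264606.2) | CC(=O)O[C@H]1CC[C@]2(C)[C@@H](CC/C(C)=C/C(=O)O)C(C)=CC[C@H]2C1(C)C | target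

**Step count and risks**

Total step count: 12. Longest linear sequence: 12 steps, from 1 to 21 (the Grignard reagent 7 is made in the flask of step 3).

Steps most likely to fail:

1. Step 10 (bears the label). What may go wrong: hydrogen-atom transfer to the C7=C8 alkene with isomerisation; back-transfer of hydrogen from C5, which would isomerise the propenyl group to the isopropylidene and endanger C5; reduction of the C4 radical before it reaches C3; or weak facial control at C3. Fallback with known chemistry, setting out from 17 and returning at 18: 17 is condensed with NH2OH·HCl in pyridine to the oxime F1, which is dehydrated (Ac2O, 100 °C) to the nitrile F2. The known Fe(acac)3/PhSiH3 HAT-initiated radical cyclization of alkene-tethered nitriles (EtOH, 60 °C) forms the same C3–C4 bond by 6-exo-dig attack of the C4 radical on the nitrile carbon and gives the ketimine F3, which is hydrolysed on acidic work-up to the 3-ketone F4. NaBH4 (MeOH, 0 °C) then attacks this 4,4-dimethyl-3-ketone from the α face to give the equatorial 3β-alcohol 18, leaving the conjugated ester alone. Any 3α-epimer from step 10 could be oxidised (Dess–Martin periodinane) to the same ketone F4 and reduced in the same way.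

2. Step 9. What may go wrong: Markovnikov oxygenation to the methyl ketone, or palladium-induced migration of the other double bonds. Fallback, setting out from 16 and returning at 17: hydroboration with disiamylborane (THF, 0 °C), which discriminates the monosubstituted alkene from the 1,1-disubstituted and trisubstituted ones and leaves the ester, gives the trialkylborane F5. Oxidation with NaBO3·4H2O gives the primary alcohol F6, and Dess–Martin periodinane (CH2Cl2, NaHCO3) oxidises it to 17.

3. Step 6. What may go wrong: the Mitsunobu displacement may fail on the hindered allylic alcohol or take the SN2′ course, which would break the stereochemical relay from C7 to C9. Fallback, setting out from 10 and returning at 13: 10 is formylated (acetic formic anhydride, pyridine, 0 °C) to the 7β-formate F7. Pd(OAc)2/PBu3 (dioxane, 100 °C; zerovalent palladium formed in the flask) ionises the formate with inversion to a π-allylpalladium formate bound on the α face; loss of CO2 gives a palladium hydride that is delivered to the more substituted terminus C9 from the same α face. This known Tsuji–Trost-type formate hydrogenolysis gives 13 with 9α-H and the C7=C8 alkene.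

Further compounds
F1 | step 10 | oxime of 17 (E/Z mixture), methyl (2E)-5-[6-(3-(hydroxyimino)propyl)-2,6-dimethyl-5-(prop-1-en-2-yl)cyclohex-2-en-1-yl]-3-methylpent-2-enoate | ON=CCC[C@]1(C)[C@@H](CC/C(C)=C/C(=O)OC)C(C)=CC[C@H]1C(C)=C
F2 | step 10 | methyl (2E)-5-[6-(2-cyanoethyl)-2,6-dimethyl-5-(prop-1-en-2-yl)cyclohex-2-en-1-yl]-3-methylpent-2-enoate | N#CCC[C@]1(C)[C@@H](CC/C(C)=C/C(=O)OC)C(C)=CC[C@H]1C(C)=C
F3 | step 10 | methyl 3-iminolabda-7,13E-dien-15-oate (N–H ketimine) | N=C1CC[C@]2(C)[C@@H](CC/C(C)=C/C(=O)OC)C(C)=CC[C@H]2C1(C)C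
F4 | step 10 | methyl 3-oxolabda-7,13E-dien-15-oate | O=C1CC[C@]2(C)[C@@H](CC/C(C)=C/C(=O)OC)C(C)=CC[C@H]2C1(C)C
F5 | step 9 | bis(3-methylbutan-2-yl)borane adduct of 16 (boron on the terminal allyl carbon, C3) | CC(C)C(C)B(CCC[C@]1(C)[C@@H](CC/C(C)=C/C(=O)OC)C(C)=CC[C@H]1C(C)=C)C(C)C(C)C
F6 | step 9 | methyl (2E)-5-[6-(3-hydroxypropyl)-2,6-dimethyl-5-(prop-1-en-2-yl)cyclohex-2-en-1-yl]-3-methylpent-2-enoate | OCCC[C@]1(C)[C@@H](CC/C(C)=C/C(=O)OC)C(C)=CC[C@H]1C(C)=C
F7 | step 6 | 7β-formate of 10 | C=CC[C@]1(C)C(CCC#C[Si](C)(C)C)=C(C)[C@@H](OC=O)C[C@H]1C(C)=C
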